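**Strategy.** The ten-membered ring is closed last by ring-closing metathesis at C4=C5, after a late boron aldol has added C2–C4. The lactone is made earlier by the key step, an aerobic Wacker-type oxidative lactonization of a γ,δ-unsaturated acid: the C12 carboxylate adds to C6 of an (E)-propenyl branch on C7 and β-hydride elimination leaves a vinyl group at C5. One operation forms the O–C6 bond, the C6 stereocentre and the metathesis handle; it exploits that C6 is both γ to C12 and allylic to the C4=C5 alkene of the ten-membered ring. The precursor, an acyclic acid, comes from an indium Barbier union of a menthol-derived keto aldehyde with a dienyl bromide.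

Key step: step 13

Remark on numbering: germacrane numbering of the target is used for all intermediates (C1 ketone, C3 carbinol, C4=C5, C6 lactone carbinol, C7, C8 angelate, C9 acetate, C10 tertiary carbinol, C11=C13 methylene, C12 lactone carbonyl); the propenyl methyl that is later lost as ethene is called C5′.

**Step 1**
Reactants: 1 3-methylfuran-2-carboxylic acid
Product: 2 (±)-5-hydroxy-3-methylfuran-2(5H)-one
Conditions: O2, hν (visible), rose bengal (cat.), MeOH, 0 °C
Reagents that add atoms: dioxygen, O=O
Why: Singlet oxygen adds [4+2] across C2/C5 of the furan and the endoperoxide fragments with loss of CO2 to the γ-hydroxybutenolide (Schenck-type furan photooxygenation), the lactol centre being racemic at this stage.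

**Step 2**
Reactants: 2 (±)-5-hydroxy-3-methylfuran-2(5H)-one; 3 (−)-menthol
Product: 4 (5R)-3-methyl-5-(menthyloxy)furan-2(5H)-one
Conditions: CSA (cat.), toluene, reflux (Dean–Stark); crystallization
Reagents that add atoms: none
Why: Acid-catalysed acetalization of the lactol gives both C5 epimers, from which the (5R)-acetal should crystallize while the other epimer is recycled by acid equilibration (Feringa-type chiral butenolide).

**Step 3**
Reactants: 4 (5R)-3-methyl-5-(menthyloxy)furan-2(5H)-one
Product: 5 (3S,4R,5R)-3,4-dihydroxy-3-methyl-5-(menthyloxy)oxolan-2-one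
Conditions: OsO4 (5 mol%), NMO, acetone/H2O, rt
Reagents that add atoms: N-methylmorpholine N-oxide, C[N+]1([O-])CCOCC1; water, O
Why: Upjohn syn-dihydroxylation should occur on the butenolide face anti to the C5 menthyloxy group, which sets C9 and C10 in one step.

**Step 4**
Reactants: 5 diol lactone
Product: 6 acetonide lactone (3aS,6R,6aR)
Conditions: Me2C(OMe)2, TsOH (cat.), acetone, rt
Reagents that add atoms: 2,2-dimethoxypropane, COC(C)(C)OC
Why: Acid-catalysed transketalization protects the cis-diol as the acetonide so that neither hydroxyl interferes with the methylenation and Barbier steps.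

**Step 5**
Reactants: 6 acetonide lactone
Product: 8 (4R,5S)-5-acetyl-2,2,5-trimethyl-1,3-dioxolane-4-carbaldehyde, via exocyclic enol ether 7 (not isolated)
Conditions: Cp2TiMe2, toluene, 70 °C, dark; then 0.5 M HCl, THF, 0 °C; used directly
Reagents that add atoms: dimethyltitanocene, [CH3-].[CH3-].[Ti+4].c1cc[cH-]c1.c1cc[cH-]c1; water, O
Why: Petasis methylenation converts the lactone carbonyl into an exocyclic enol ether, whose cold acid hydration gives a methyl hemiketal that opens to the C1 methyl ketone and a hemiacetal that loses menthol to free the C8 aldehyde, the acetonide surviving the brief dilute acid.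

**Step 6**
Reactants: 9 (E)-but-2-enal; 10 tert-butyl acrylate
Product: 11 (±)-tert-butyl (4E)-3-hydroxy-2-methylidenehex-4-enoate
Conditions: DABCO (0.5 equiv), neat, rt
Reagents that add atoms: none
Why: Morita–Baylis–Hillman reaction in which the DABCO-derived acrylate enolate adds 1,2 to the enal, the carbinol centre being irrelevant because it is lost in the next step.

**Step 7**
Reactants: 11 Morita–Baylis–Hillman alcohol
Product: 12 tert-butyl (2Z,4E)-2-(bromomethyl)hexa-2,4-dienoate
Conditions: NBS, Me2S, CH2Cl2, 0 °C to rt
Reagents that add atoms: N-bromosuccinimide, O=C1CCC(=O)N1Br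
Why: Corey–Kim-type activation of the alcohol followed by SN2′ attack of bromide gives the rearranged primary allylic bromide, the (2Z)-isomer with the ester trans to the propenyl group being thermodynamically favoured.

**Step 8**
Reactants: 8 keto aldehyde; 12 dienyl bromide
Product: 13 Barbier adduct (7R,8S,9S,10S; tert-butyl ester, free C8 hydroxyl, C9/C10 acetonide)
Conditions: indium powder, THF/H2O (1:1), rt
Reagents that add atoms: none
Why: Indium Barbier allylation in which the allylindium from 12 attacks the aldehyde through its γ-carbon (C7) in a chair transition state, the (Z)-reagent giving the 7,8-syn relationship and Felkin–Anh addition to the acetonide-protected α-oxygenated aldehyde giving the 8,9-anti relationship, so that C7 and C8 are set together.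

**Step 9**
Reactants: 13 Barbier adduct; 14 angelic acid
Product: 15 C8 angelate
Conditions: 2,4,6-Cl3C6H2COCl, Et3N, toluene, rt; then 13, DMAP, 70 °C
Reagents that add atoms: none
Why: Yamaguchi esterification through the mixed 2,4,6-trichlorobenzoic anhydride acylates the hindered C8 hydroxyl under conditions known to preserve the (Z)-geometry of angelates.

**Step 10**
Reactants: 15 C8 angelate
Product: 16 C9,C10-diol
Conditions: AcOH/H2O (4:1), 45 °C
Reagents that add atoms: none
Why: Mild aqueous acid hydrolyses the acetonide while the tert-butyl ester and the angelate should survive.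

**Step 11**
Reactants: 16 C9,C10-diol
Product: 17 C9 acetate
Conditions: Ac2O, pyridine, 0 °C to rt
Reagents that add atoms: acetic anhydride, CC(=O)OC(C)=O
Why: Acetylation is selective for the secondary C9 hydroxyl because the tertiary C10 hydroxyl is unreactive without a strong acylation catalyst.

**Step 12**
Reactants: 17 C9 acetate
Product: 18 seco-acid (free C12 acid, (E)-propenyl on C7)
Conditions: TFA/CH2Cl2 (1:4), 0 °C
Reagents that add atoms: none
Why: Acidolysis of the tert-butyl ester with loss of isobutene frees the C12 acid without touching the acetate and angelate esters.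

**Step 13**
Reactants: 18 seco-acid
Product: 19 trans-α-methylene-γ-vinyl lactone (6R,7S)
Conditions: Pd(OAc)2 (10 mol%), NaOAc, O2 (1 atm), DMSO, rt
Reagents that add atoms: none
Why: Palladium diacetate forms the divalent palladium carboxylate of 18, the (E)-C5=C6 alkene coordinates, the carboxylate oxygen adds to C6 and the σ-alkylpalladium at C5 undergoes β-hydride elimination toward the C5′ methyl to give the C5 vinyl group, the palladium hydride being reoxidized by O2 in DMSO. The closest known reaction type is the aerobic oxidative cyclization of 4-alkenoic acids to γ-alkenyl-γ-butyrolactones (intramolecular Wacker-type acyloxypalladation). The lactone ring closes in the 5-exo-trig mode through the new O–C6 bond. The new C6 stereocentre is controlled by the adjacent C7 centre: in the envelope transition state the C8 chain on C7 and the palladium-bearing C5 on C6 both sit pseudo-equatorial, and reversible acyloxypalladation should funnel material through the trans σ-alkyl intermediate to the trans lactone. The step needs 5-exo over 6-endo attack, elimination away from the oxygen-bearing C6, and chemoselectivity over the acrylate and angelate alkenes and the C10 hydroxyl; these are secured by the γ,δ-position of the alkene, the reluctance to form an enol ester, the electron-poor character of the conjugated alkenes and the higher nucleophilicity of the carboxylate.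

**Step 14**
Reactants: 19 vinyl lactone methyl ketone; 20 methacrolein
Product: 22 seco-diene aldol (3S), via boron enolate 21 (not isolated)
Conditions: Ipc2BCl (one enantiomer, whichever gives the (3S)-aldol), Et3N, Et2O, −78 to 0 °C; then 20, −78 to −20 °C; then MeOH, pH 7 buffer, H2O2, 0 °C
Reagents that add atoms: none
Why: Paterson-type boron aldol in which enolization can occur only toward C2 because C10 is quaternary, the diisopinocampheylboron enolate adds 1,2 to methacrolein through a cyclic transition state, and the Ipc ligands are relied on for the facial selectivity that sets C3 as S.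

**Step 15**
Reactants: 22 seco-diene aldol
Product: 23 target, (3S,6R,7S,8S,9S,10S)-9-acetoxy-8-angeloyloxy-3,10-dihydroxy-1-oxogermacra-4Z,11(13)-dien-12,6-olide
Conditions: second-generation Hoveyda–Grubbs catalyst (15 mol%), 1,4-benzoquinone (cat.), toluene (0.5 mM), 80 °C
Reagents that add atoms: none
Why: Ring-closing metathesis in which the catalyst loads on the C5 vinyl group and closes onto the 1,1-disubstituted C4 olefin with loss of ethene, the ten-membered ring being expected to take up the trisubstituted alkene in the (Z)-geometry, while benzoquinone suppresses ruthenium hydride isomerization of the allylic alcohol.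

**Compound list**

1 | 3-methylfuran-2-carboxylic acid | Cc1ccoc1C(=O)O | starting material
2 | (±)-5-hydroxy-3-methylfuran-2(5H)-one | CC1=CC(O)OC1=O | intermediate
3 | (−)-menthol, (1R,2S,5R)-5-methyl-2-(propan-2-yl)cyclohexan-1-ol | C[C@@H]1CC[C@H]([C@@H](C1)O)C(C)C | starting material
4 | (5R)-3-methyl-5-[(1R,2S,5R)-menthyloxy]furan-2(5H)-one | CC1=C[C@H](O[C@@H]2C[C@H](C)CC[C@H]2C(C)C)OC1=O | intermediate
5 | (3S,4R,5R)-3,4-dihydroxy-3-methyl-5-[(1R,2S,5R)-menthyloxy]oxolan-2-one | O[C@H]1[C@H](O[C@@H]2C[C@H](C)CC[C@H]2C(C)C)OC(=O)[C@@]1(C)O | intermediate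
6 | (3aS,6R,6aR)-2,2,3a-trimethyl-6-[(1R,2S,5R)-menthyloxy]dihydrofuro[3,4-d][1,3]dioxol-4(3aH)-one | CC1(C)O[C@H]2[C@H](O[C@@H]3C[C@H](C)CC[C@H]3C(C)C)OC(=O)[C@@]2(C)O1 | intermediate
7 | (3aS,6R,6aR)-2,2,3a-trimethyl-4-methylidene-6-[(1R,2S,5R)-menthyloxy]tetrahydrofuro[3,4-d][1,3]dioxole (exocyclic enol ether) | CC1(C)O[C@H]2[C@H](O[C@@H]3C[C@H](C)CC[C@H]3C(C)C)OC(=C)[C@@]2(C)O1 | intermediate
8 | (4R,5S)-5-acetyl-2,2,5-trimethyl-1,3-dioxolane-4-carbaldehyde | O=C[C@@H]1OC(C)(C)O[C@]1(C)C(C)=O | intermediate
9 | (E)-but-2-enal (crotonaldehyde) | C/C=C/C=O | starting material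
10 | tert-butyl acrylate | C=CC(=O)OC(C)(C)C | starting material
11 | (±)-tert-butyl (4E)-3-hydroxy-2-methylidenehex-4-enoate | C/C=C/C(O)C(=C)C(=O)OC(C)(C)C | intermediate
12 | tert-butyl (2Z,4E)-2-(bromomethyl)hexa-2,4-dienoate | C/C=C/C=C(\CBr)C(=O)OC(C)(C)C | intermediate
13 | tert-butyl (3R,4S)-4-[(4S,5S)-5-acetyl-2,2,5-trimethyl-1,3-dioxolan-4-yl]-4-hydroxy-2-methylidene-3-[(1E)-prop-1-en-1-yl]butanoate | C=C(C(=O)OC(C)(C)C)[C@@H](/C=C/C)[C@H](O)[C@@H]1OC(C)(C)O[C@]1(C)C(C)=O | intermediate
14 | angelic acid, (2Z)-2-methylbut-2-enoic acid | C/C=C(/C)C(=O)O | starting material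
15 | tert-butyl (3R,4S)-4-[(4S,5S)-5-acetyl-2,2,5-trimethyl-1,3-dioxolan-4-yl]-2-methylidene-4-{[(2Z)-2-methylbut-2-enoyl]oxy}-3-[(1E)-prop-1-en-1-yl]butanoate | C=C(C(=O)OC(C)(C)C)[C@@H](/C=C/C)[C@H](OC(=O)/C(C)=C\C)[C@@H]1OC(C)(C)O[C@]1(C)C(C)=O | intermediate
16 | tert-butyl (3R,4S,5S,6S)-5,6-dihydroxy-6-methyl-2-methylidene-4-{[(2Z)-2-methylbut-2-enoyl]oxy}-7-oxo-3-[(1E)-prop-1-en-1-yl]octanoate | C=C(C(=O)OC(C)(C)C)[C@@H](/C=C/C)[C@H](OC(=O)/C(C)=C\C)[C@H](O)[C@](C)(O)C(C)=O | intermediate
17 | tert-butyl (3R,4S,5S,6S)-5-acetoxy-6-hydroxy-6-methyl-2-methylidene-4-{[(2Z)-2-methylbut-2-enoyl]oxy}-7-oxo-3-[(1E)-prop-1-en-1-yl]octanoate | C=C(C(=O)OC(C)(C)C)[C@@H](/C=C/C)[C@H](OC(=O)/C(C)=C\C)[C@H](OC(C)=O)[C@](C)(O)C(C)=O | intermediate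
18 | (3R,4S,5S,6S)-5-acetoxy-6-hydroxy-6-methyl-2-methylidene-4-{[(2Z)-2-methylbut-2-enoyl]oxy}-7-oxo-3-[(1E)-prop-1-en-1-yl]octanoic acid | C=C(C(=O)O)[C@@H](/C=C/C)[C@H](OC(=O)/C(C)=C\C)[C@H](OC(C)=O)[C@](C)(O)C(C)=O | intermediate
19 | (1S,2S,3S)-2-acetoxy-1-[(2R,3S)-2-ethenyl-4-methylidene-5-oxooxolan-3-yl]-3-hydroxy-3-methyl-4-oxopentyl (2Z)-2-methylbut-2-enoate | C=C1C(=O)O[C@H](C=C)[C@H]1[C@H](OC(=O)/C(C)=C\C)[C@H](OC(C)=O)[C@](C)(O)C(C)=O | intermediate
20 | methacrolein (2-methylprop-2-enal) | C=C(C)C=O | starting material
21 | bis(diisopinocampheylboryl) derivative of 19 (C1=C2 enol borinate, C10 borinate; the SMILES omits the stereocentres of the Ipc ligands) | C=C1C(=O)O[C@H](C=C)[C@H]1[C@H](OC(=O)/C(C)=C\C)[C@H](OC(C)=O)[C@](C)(OB(C2CC3CC(C2C)C3(C)C)C2CC3CC(C2C)C3(C)C)C(=C)OB(C2CC3CC(C2C)C3(C)C)C2CC3CC(C2C)C3(C)C | intermediate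
22 | (1S,2S,3S,6S)-2-acetoxy-1-[(2R,3S)-2-ethenyl-4-methylidene-5-oxooxolan-3-yl]-3,6-dihydroxy-3,7-dimethyl-4-oxooct-7-en-1-yl (2Z)-2-methylbut-2-enoate | C=C1C(=O)O[C@H](C=C)[C@H]1[C@H](OC(=O)/C(C)=C\C)[C@H](OC(C)=O)[C@](C)(O)C(=O)C[C@H](O)C(C)=C | intermediate
23 | (3S,6R,7S,8S,9S,10S)-9-acetoxy-8-angeloyloxy-3,10-dihydroxy-1-oxogermacra-4Z,11(13)-dien-12,6-olide | C=C1C(=O)O[C@@H]2/C=C(/C)[C@@H](O)CC(=O)[C@@](C)(O)[C@@H](OC(C)=O)[C@@H](OC(=O)/C(C)=C\C)[C@@H]12 | target

**Step count and risks**

Total step count: 15. Longest linear sequence: 13 steps (steps 1–5 and 8–15); steps 6–7 form the two-step side branch to bromide 12.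

The three steps most likely to fail:

Step 15, ring-closing metathesis. The ruthenium alkylidene formed at the C5 vinyl group may dimerize by cross metathesis instead of closing the strained ten-membered ring onto the hindered 1,1-disubstituted olefin, or the ring may close with the (E)-geometry. The fallback is a relay ring-closing metathesis that sets out from compound 19. The aldol of step 14 would be run with (2E)-2-methylocta-2,7-dienal F1 (made by Wittig reaction of hex-5-enal with 2-(triphenylphosphoranylidene)propanal) in place of methacrolein, giving the relay diene F2. The second-generation Grubbs catalyst then loads on the unhindered terminal olefin of the tether and expels cyclopentene, which places the alkylidene on C4; this carbene can only close onto the C5 vinyl group. The sequence comes back to the route at compound 23.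

Step 14, boron aldol. Facial selectivity at C3 may be poor under the combined influence of the Ipc ligands and the C10 centre, and acyl migration between O9 and O10 may occur under the amine and boron conditions. The fallback is a chromium Reformatsky reaction that sets out from compound 19. TMSOTf and Et3N would give the bis(trimethylsilyl) enol ether F3, in which the C10 hydroxyl is silylated as well. NBS at −78 °C would convert it into the bromomethyl ketone F4. CrCl2 with catalytic lithium iodide in THF would then generate a chromium enolate under neutral conditions that adds 1,2 to methacrolein. Mild acidic work-up removes the silyl ether, the C3 epimers are separated by chromatography, and the sequence comes back to the route at compound 22.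

Step 13, oxidative lactonization. The trans/cis selectivity at C6 may be low, and palladium may shift the skipped diene through the doubly allylic C7–H. The fallback is selenolactonization followed by selenoxide elimination, setting out from compound 18. PhSeCl in CH2Cl2 at room temperature (reversible, thermodynamic conditions) should give the trans phenylselanyl lactone F5 by anti addition across C5=C6. Oxidation with H2O2 and pyridine and syn elimination of the selenoxide away from the lactone oxygen would then give the vinyl lactone, coming back to the route at compound 19.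

**Further compounds**

F1 | step 15 | (2E)-2-methylocta-2,7-dienal | C=CCCC/C=C(\C)C=O
F2 | step 15 | relay diene: 22 carrying an (E)-pent-4-enyl chain on the terminal olefin carbon of C4 | C=C1C(=O)O[C@H](C=C)[C@H]1[C@H](OC(=O)/C(C)=C\C)[C@H](OC(C)=O)[C@](C)(O)C(=O)C[C@H](O)/C(C)=C/CCCC=C
F3 | step 14 | bis(trimethylsilyl) derivative of 19 (C1=C2 silyl enol ether, C10 silyl ether) | C=C1C(=O)O[C@H](C=C)[C@H]1[C@H](OC(=O)/C(C)=C\C)[C@H](OC(C)=O)[C@](C)(O[Si](C)(C)C)C(=C)O[Si](C)(C)C
F4 | step 14 | C2-bromo derivative of 19 with C10 trimethylsilyl ether (bromomethyl ketone) | C=C1C(=O)O[C@H](C=C)[C@H]1[C@H](OC(=O)/C(C)=C\C)[C@H](OC(C)=O)[C@](C)(O[Si](C)(C)C)C(=O)CBr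
F5 | step 13 | trans lactone with a (1R)-1-(phenylselanyl)ethyl group at C6 in place of the vinyl group of 19 | C=C1C(=O)O[C@H]([C@@H](C)[Se]c2ccccc2)[C@H]1[C@H](OC(=O)/C(C)=C\C)[C@H](OC(C)=O)[C@](C)(O)C(C)=O
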